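Assumptions: the target has no stereocentres (it is achiral), so there is no enantiomer to control. The SMILES shows the free hydrogen sulfate, so the last step ends with a cold H⁺ exchange; in practice the compound is better stored as its Na⁺ or K⁺ salt.

## Retrosynthetic overview

1. The target comes from fluoride desilylation of a 5,7-bis(TIPS) flavone that already carries the 4'-sulfate as a Bu4N⁺ salt (sulfate-first, so no late regioselective sulfation).
2. Ring C, the only ring built, is formed last by a Pd three-component carbonylative annulation: o-iodophenol + CO (becomes C4) + 4-ethynylphenyl sulfate (C2, C3 and ring B).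
3. The iodophenol comes from ortho-iodination of a symmetric 3,5-bis(silyloxy)-4-methoxyphenol.
4. That phenol comes from sterically controlled Ir C–H borylation/oxidation of bis-TIPS 2-methoxyresorcinol, which sets the 5,6,7-oxygenation with the 6-OMe in place from the start.
5. Rings A and B are purchased aromatics; the usual acetophenone, chalcone and Baker–Venkataraman chemistry is not used.

## Route

**Step 1**
Reactants: 1, 2-methoxyresorcinol (2-methoxybenzene-1,3-diol)
Product: 2, 2-methoxy-1,3-bis(triisopropylsilyloxy)benzene
Conditions: TIPSCl (2.4 eq), imidazole (5 eq), DMF, rt → 40 °C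
Reagents that add atoms: triisopropylsilyl chloride, CC(C)[Si](Cl)(C(C)C)C(C)C
Why: Standard phenol O-silylation; TIPS has no aryl C–H to compete in step 2, blocks both positions ortho to oxygen, and is later removed by fluoride, which a sulfate tolerates.

**Step 2**
Reactants: 2, 2-methoxy-1,3-bis(triisopropylsilyloxy)benzene
Product: 3, 2-[4-methoxy-3,5-bis(triisopropylsilyloxy)phenyl]-4,4,5,5-tetramethyl-1,3,2-dioxaborolane
Conditions: [Ir(OMe)(cod)]2 (2 mol%), 3,4,7,8-Me4-phenanthroline (4 mol%), B2pin2 (1.0 eq), THF, 80 °C
Reagents that add atoms: bis(pinacolato)diboron, CC1(C)OB(OC1(C)C)B1OC(C)(C)C(C)(C)O1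
Why: Ir-catalysed aromatic C–H borylation is sterically controlled, and C5 is the only C–H not ortho to a substituent, so a single regioisomer is expected.

**Step 3**
Reactants: 3, the aryl pinacol boronate
Product: 4, 4-methoxy-3,5-bis(triisopropylsilyloxy)phenol
Conditions: 30% H2O2, 1 M NaOH, THF, 0 °C, 20 min; quench with Na2S2O3/NH4Cl (can be telescoped with step 2)
Reagents that add atoms: hydrogen peroxide, OO
Why: Boronate oxidation with 1,2-aryl shift from B to O; brief cold base leaves aryl TIPS ethers intact.

**Step 4**
Reactants: 4, 4-methoxy-3,5-bis(triisopropylsilyloxy)phenol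
Product: 5, 2-iodo-4-methoxy-3,5-bis(triisopropylsilyloxy)phenol
Conditions: NIS (1.0 eq), CH2Cl2, −40 → 0 °C, dark
Reagents that add atoms: N-iodosuccinimide, O=C1CCC(=O)N1I
Why: Electrophilic aromatic iodination; the only two free ring positions are ortho to the free OH and equivalent by symmetry, so mono-iodination gives one product.

**Step 5** (convergent branch)
Reactants: 6, 4-ethynylphenol
Product: 7, tetrabutylammonium 4-ethynylphenyl sulfate
Conditions: SO3·pyridine (3 eq), pyridine/MeCN, rt; then aq. Bu4NHSO4 (pH 7), extract into CH2Cl2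
Reagents that add atoms: sulfur trioxide–pyridine, [O-]S(=O)(=O)[n+]1ccccc1; tetrabutylammonium hydrogen sulfate (counter-ion), CCCC[N+](CCCC)(CCCC)CCCC.OS(=O)(=O)[O-]
Why: Phenol O-sulfation with an SO3–amine complex, which does not touch the alkyne; ion-pairing with Bu4N⁺ gives an organic-soluble, chromatographable sulfate monoester salt.

**Step 6** (key step)
Reactants: 5, the iodophenol; 7, tetrabutylammonium 4-ethynylphenyl sulfate (1.3 eq)
Product: 8, tetrabutylammonium 4-[6-methoxy-4-oxo-5,7-bis(triisopropylsilyloxy)-4H-chromen-2-yl]phenyl sulfate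
Conditions: PdCl2(dppf) (5 mol%), CO (10 bar), Et2NH/DMF 1:4, 80 °C, Cu-free, degassed; workup CH2Cl2/aq. Bu4NHSO4
Reagents that add atoms: carbon monoxide, [C-]#[O+] (the Bu4N⁺ counter-ion is carried from 7 and restored by the Bu4NHSO4 wash)
Why: Carbonylative Sonogashira annulation: oxidative addition, CO insertion and alkynylation give an o-hydroxyaryl ynone, Et2NH adds to form a β-aminoenone, and the phenoxide closes 6-endo with loss of Et2NH to give the flavone rather than the aurone. The sulfate monoester anion is inert to Pd(0), CO and amines, and only one phenol oxygen is free, so the 6-OMe regiochemistry is fixed.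

**Step 7**
Reactants: 8, the bis-TIPS flavone sulfate Bu4N⁺ salt
Product: 9, hispidulin 4'-sulfate (4-(5,7-dihydroxy-6-methoxy-4-oxo-4H-chromen-2-yl)phenyl hydrogen sulfate)
Conditions: TBAF (3 eq), THF, 0 °C → rt; C18 reverse-phase; Dowex 50WX8 (H⁺ form), MeOH/H2O, 0 °C; lyophilise
Reagents that add atoms: none
Why: Fluoride cleaves both aryl Si–O bonds while aryl sulfate monoesters are stable to fluoride and base; the cation-exchange resin removes Bu4N⁺ and delivers the free acid without hot acid.

## Compound list

1 | 2-methoxyresorcinol | COc1c(O)cccc1O | starting material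
2 | 2-methoxy-1,3-bis(triisopropylsilyloxy)benzene | COc1c(O[Si](C(C)C)(C(C)C)C(C)C)cccc1O[Si](C(C)C)(C(C)C)C(C)C | intermediate
3 | 2-[4-methoxy-3,5-bis(triisopropylsilyloxy)phenyl]-4,4,5,5-tetramethyl-1,3,2-dioxaborolane | COc1c(O[Si](C(C)C)(C(C)C)C(C)C)cc(B2OC(C)(C)C(C)(C)O2)cc1O[Si](C(C)C)(C(C)C)C(C)C | intermediate
4 | 4-methoxy-3,5-bis(triisopropylsilyloxy)phenol | COc1c(O[Si](C(C)C)(C(C)C)C(C)C)cc(O)cc1O[Si](C(C)C)(C(C)C)C(C)C | intermediate
5 | 2-iodo-4-methoxy-3,5-bis(triisopropylsilyloxy)phenol | COc1c(O[Si](C(C)C)(C(C)C)C(C)C)cc(O)c(I)c1O[Si](C(C)C)(C(C)C)C(C)C | intermediate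
6 | 4-ethynylphenol | C#Cc1ccc(O)cc1 | starting material
7 | tetrabutylammonium 4-ethynylphenyl sulfate | C#Cc1ccc(OS(=O)(=O)[O-])cc1.CCCC[N+](CCCC)(CCCC)CCCC | intermediate
8 | tetrabutylammonium 4-[6-methoxy-4-oxo-5,7-bis(triisopropylsilyloxy)-4H-chromen-2-yl]phenyl sulfate | COc1c(O[Si](C(C)C)(C(C)C)C(C)C)cc2oc(-c3ccc(OS(=O)(=O)[O-])cc3)cc(=O)c2c1O[Si](C(C)C)(C(C)C)C(C)C.CCCC[N+](CCCC)(CCCC)CCCC | intermediate
9 | hispidulin 4'-sulfate | COc1c(O)cc2oc(-c3ccc(OS(=O)(=O)O)cc3)cc(=O)c2c1O | target

## Summary

Total steps: 7. Longest linear sequence: 6 (steps 1–4, 6, 7); step 5 is a one-step side branch.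

Steps most likely to fail, with fallbacks:

1. **Step 6, carbonylative annulation.** The iodide is hindered and electron-rich, and aurone, non-carbonylative benzofuran, diethylamide, or premature loss of the 5-OTIPS (which would allow the 8-methoxy regioisomer) could compete. Fallback: abandon the three-component coupling. Protect the OH of 5 as its MOM ether, do I/Mg exchange (iPrMgCl·LiCl), add to the Weinreb amide of 3-(4-benzyloxyphenyl)propiolic acid to give the ynone, then unmask the phenol and cyclise 6-endo with Et2NH. The 4'-OBn is then removed by hydrogenolysis and the sulfate installed afterwards with SO3·pyridine, before desilylation.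

2. **Step 4, mono-iodination.** Di-iodination or oxidation of the very electron-rich phenol to a quinone is possible. Fallback: avoid electrophilic halogenation. Convert 4 to its O-MOM ether and use directed ortho-lithiation (s-BuLi/TMEDA, −78 °C), quenching with I2 or directly with the alkynyl Weinreb amide above, which also removes the need for an iodide.

3. **Step 7, desilylation and isolation of the free acid.** Aryl hydrogen sulfates can autocatalytically hydrolyse on concentration, and separating Bu4N⁺/fluoride residues is awkward. Fallback: switch to a sulfate-last endgame. Run step 6 with 1-(benzyloxy)-4-ethynylbenzene, hydrogenolyse the 4'-benzyl ether (H2, Pd/C), sulfate the free 4'-OH of the 5,7-bis-TIPS flavone with SO3·NMe3, desilylate with KF/MeOH, and isolate as the potassium salt, acidifying only immediately before use.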